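**Plan**
- Retrosynthesis: ring C is opened at O1–C2 and C4–C4a together, giving a 3,5-disilylated phloroglucinol (O,C-bisnucleophile) and a 2-arylacryloyl unit C2–C3–C4 carried by ring B. The acrylic acid is traced to an 8-acetyl-2H-chromene, the pyran of ring B to an aryl 1,1-dimethylpropargyl ether, and that to 2,4-dihydroxyacetophenone.
- Enabling feature: ring A is a phloroglucinol, so C4a is ortho to O1 and ortho/para to O5 and O7, and both ortho carbons of a 3,5-disilylated phenol are identical. C2 is an unsubstituted CH2 β to C4=O, so C2–C3–C4 is an acryloyl group that takes C4a at its acyl carbon and O1 at its terminal carbon.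
- Forward order: pyran of ring B (Claisen/electrocyclisation), then the acrylic acid (Shapiro/CO2), then ring C last, closed in one operation that also joins the two halves.
- Stereochemistry: C3, the only stereocenter, is α to C4=O and benzylic, hence labile. It is formed racemic in the annulation, then set by asymmetric transfer hydrogenation with dynamic kinetic resolution (catalyst control, cis-(3R,4R) alcohol); C4 is re-oxidised and the silyl groups are removed without free base.

Key step: step 7

Remark on the chemistry: the C3–H of an isoflavanone is epimerised by amine or stronger bases, so once C3 is fixed (after step 8) the medium is kept buffered and free of strong base.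

**Step 1**
Reactants: 1 1-(2,4-dihydroxyphenyl)ethan-1-one
Product: 2 1-[2-hydroxy-4-(triisopropylsilyloxy)phenyl]ethan-1-one
Conditions: TIPSCl, imidazole, DMF, 0 °C → rt
Reagents that add atoms: chlorotriisopropylsilane (TIPSCl), CC(C)[Si](Cl)(C(C)C)C(C)C
Why: Silyl ether formation; the 2-OH is hydrogen-bonded to the acetyl carbonyl and hindered, so the bulky silyl chloride should take only the 4-OH.

**Step 2**
Reactants: 2 1-[2-hydroxy-4-(triisopropylsilyloxy)phenyl]ethan-1-one; 3 3-chloro-3-methylbut-1-yne
Product: 4 1-[2-(2-methylbut-3-yn-2-yloxy)-4-(triisopropylsilyloxy)phenyl]ethan-1-one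
Conditions: DBU, CuCl2 (cat.), MeCN, 0 °C → rt
Reagents that add atoms: none
Why: Copper-catalysed propargylic etherification (phenoxide attack on a copper acetylide/allenylidene formed from the tertiary propargylic chloride), a method suited to electron-poor phenoxides for which plain SN2 alkylation fails.

**Step 3**
Reactants: 4 1-[2-(2-methylbut-3-yn-2-yloxy)-4-(triisopropylsilyloxy)phenyl]ethan-1-one
Product: 6 1-[2,2-dimethyl-5-(triisopropylsilyloxy)-2H-chromen-8-yl]ethan-1-one, via allenylphenol 5 (not isolated)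
Conditions: N,N-diethylaniline, 170 °C
Reagents that add atoms: none
Why: Aromatic propargyl Claisen rearrangement to the only free ortho carbon (the other carries the acetyl group), then 1,5-hydrogen shift and oxa-6π electrocyclisation of 5, should give the 2,2-dimethyl-2H-chromene with the ring oxygen next to the acetyl-bearing carbon.

**Step 4**
Reactants: 6 1-[2,2-dimethyl-5-(triisopropylsilyloxy)-2H-chromen-8-yl]ethan-1-one
Product: 7 N'-{1-[2,2-dimethyl-5-(triisopropylsilyloxy)-2H-chromen-8-yl]ethylidene}-2,4,6-triisopropylbenzenesulfonohydrazide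
Conditions: 2,4,6-triisopropylbenzenesulfonohydrazide, PPTS (cat.), THF, rt
Reagents that add atoms: 2,4,6-triisopropylbenzenesulfonohydrazide, CC(C)c1cc(C(C)C)c(S(=O)(=O)NN)c(C(C)C)c1
Why: Hydrazone condensation of the methyl ketone; the triisopropylphenyl group is chosen because it cannot be ortho-lithiated in the next step.

**Step 5**
Reactants: 7 N'-{1-[2,2-dimethyl-5-(triisopropylsilyloxy)-2H-chromen-8-yl]ethylidene}-2,4,6-triisopropylbenzenesulfonohydrazide
Product: 9 2-[2,2-dimethyl-5-(triisopropylsilyloxy)-2H-chromen-8-yl]prop-2-enoic acid, via vinyllithium 8 (not isolated)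
Conditions: n-BuLi (2.2 equiv), THF, −78 → 0 °C; CO2, −78 °C; 1 M HCl, 0 °C
Reagents that add atoms: carbon dioxide, O=C=O
Why: Shapiro reaction: the hydrazone dianion loses sulfinate and N2 to give the 1-arylvinyllithium 8, whose carboxylation should give the 2-arylacrylic acid with the alkene fixed at the former methyl carbon.

**Step 6**
Reactants: 10 benzene-1,3,5-triol
Product: 11 3,5-bis(triisopropylsilyloxy)phenol
Conditions: TIPSCl (2 equiv), imidazole, DMF, 0 °C → rt
Reagents that add atoms: chlorotriisopropylsilane (TIPSCl), CC(C)[Si](Cl)(C(C)C)C(C)C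
Why: Statistical silyl ether formation on a threefold-symmetric triol, so only one bis-ether constitution can form and the mono- and tris-ethers are removed by chromatography.

**Step 7**
Reactants: 9 2-[2,2-dimethyl-5-(triisopropylsilyloxy)-2H-chromen-8-yl]prop-2-enoic acid; 11 3,5-bis(triisopropylsilyloxy)phenol
Product: 15 rac-3-[2,2-dimethyl-5-(triisopropylsilyloxy)-2H-chromen-8-yl]-5,7-bis(triisopropylsilyloxy)chroman-4-one, via acid chloride 12 (not isolated), via magnesium phenolate 13 (not isolated), via hydroxy enone 14 (not isolated)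
Conditions: 9, 1-chloro-N,N,2-trimethylprop-1-en-1-amine, CH2Cl2, 0 °C; 11, EtMgBr, Et2O then toluene, 0 °C; mix, toluene, 0 °C → rt; aq NaHCO3
Reagents that add atoms: none
Why: The acid is converted under neutral conditions into acid chloride 12, which binds through its carbonyl oxygen to the magnesium of phenolate 13; within this six-membered chelate the ortho carbon of 13 (the future C4a) attacks the acyl carbon (C4), chloride leaves and the dienone rearomatises to the chelated 2-hydroxyaryl 1-arylvinyl ketone 14. The phenolic oxygen of 14 (O1) then adds to the unsubstituted terminal CH2 of the enone (C2) and the enol ketonises, so ring C closes by a 6-endo-trig oxa-Michael addition. The closest known reaction types are the coordination-directed ortho-acylation of bromomagnesium phenolates by acyl chlorides (a templated Friedel–Crafts acylation) and the oxa-Michael closure of 2-hydroxyphenyl 1-arylvinyl ketones that ends the classical deoxybenzoin–formaldehyde isoflavanone synthesis. The new stereocenter C3 arises by uncontrolled protonation of the enol and is deliberately left racemic, because it is labile and is fixed by catalyst control in step 8. The step needs C- over O-acylation and 1,2- over 1,4-attack, which the magnesium template in a non-coordinating solvent and the threefold activation of C4a (ortho to OMg, ortho and para to the two silyloxy groups) should secure, and it needs no regiocontrol because both ortho carbons of 11 are equivalent by symmetry. The medium contains no protic acid or strong Lewis acid and should therefore spare the acid-sensitive 2,2-dimethylchromene of ring B and the aryl silyl ethers.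

**Step 8**
Reactants: 15 rac-3-[2,2-dimethyl-5-(triisopropylsilyloxy)-2H-chromen-8-yl]-5,7-bis(triisopropylsilyloxy)chroman-4-one
Product: 16 (3R,4R)-3-[2,2-dimethyl-5-(triisopropylsilyloxy)-2H-chromen-8-yl]-5,7-bis(triisopropylsilyloxy)chroman-4-ol (cis)
Conditions: RuCl(p-cymene)[(R,R)-TsDPEN] (cat.), HCO2H, Et3N, EtOAc, 40 °C
Reagents that add atoms: none
Why: Noyori asymmetric transfer hydrogenation with dynamic kinetic resolution, a reaction type established on 2'-oxygenated isoflavanones: Et3N interconverts the C3 epimers of 15 through the enol, the (R,R) catalyst should give the (4R) benzylic alcohol in its usual sense for aryl ketones, and hydride delivery anti to the C3 aryl group makes the ring cis and therefore (3R).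

**Step 9**
Reactants: 16 (3R,4R)-3-[2,2-dimethyl-5-(triisopropylsilyloxy)-2H-chromen-8-yl]-5,7-bis(triisopropylsilyloxy)chroman-4-ol
Product: 17 (3R)-3-[2,2-dimethyl-5-(triisopropylsilyloxy)-2H-chromen-8-yl]-5,7-bis(triisopropylsilyloxy)chroman-4-one
Conditions: Dess–Martin periodinane, pyridine, CH2Cl2, 0 °C
Reagents that add atoms: none
Why: Dess–Martin oxidation returns the benzylic alcohol to the C4 ketone in a buffered medium that should neither ionise the electron-rich benzylic alcohol nor enolise the product, so C3 keeps its R configuration.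

**Step 10**
Reactants: 17 (3R)-3-[2,2-dimethyl-5-(triisopropylsilyloxy)-2H-chromen-8-yl]-5,7-bis(triisopropylsilyloxy)chroman-4-one
Product: 18 (3R)-5,7-dihydroxy-3-(5-hydroxy-2,2-dimethyl-2H-chromen-8-yl)chroman-4-one
Conditions: Bu4NF, AcOH (1.2 equiv per fluoride), THF, 0 °C
Reagents that add atoms: none
Why: Fluoride cleavage of the three aryl silyl ethers with acetic acid as buffer, so no free phenoxide or fluoride base is present to epimerise C3 or open ring C by retro-oxa-Michael reaction, and the chromene is inert.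

**Compound list**
1 | 1-(2,4-dihydroxyphenyl)ethan-1-one | CC(=O)c1ccc(O)cc1O | starting material
2 | 1-[2-hydroxy-4-(triisopropylsilyloxy)phenyl]ethan-1-one | CC(=O)c1ccc(O[Si](C(C)C)(C(C)C)C(C)C)cc1O | intermediate
3 | 3-chloro-3-methylbut-1-yne | C#CC(C)(C)Cl | starting material
4 | 1-[2-(2-methylbut-3-yn-2-yloxy)-4-(triisopropylsilyloxy)phenyl]ethan-1-one | CC(=O)c1ccc(O[Si](C(C)C)(C(C)C)C(C)C)cc1OC(C)(C)C#C | intermediate
5 | 1-[2-hydroxy-3-(3-methylbuta-1,2-dien-1-yl)-4-(triisopropylsilyloxy)phenyl]ethan-1-one | CC(=O)c1ccc(O[Si](C(C)C)(C(C)C)C(C)C)c(C=C=C(C)C)c1O | intermediate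
6 | 1-[2,2-dimethyl-5-(triisopropylsilyloxy)-2H-chromen-8-yl]ethan-1-one | CC(=O)c1ccc(O[Si](C(C)C)(C(C)C)C(C)C)c2C=CC(C)(C)Oc12 | intermediate
7 | N'-{1-[2,2-dimethyl-5-(triisopropylsilyloxy)-2H-chromen-8-yl]ethylidene}-2,4,6-triisopropylbenzenesulfonohydrazide | CC(=NNS(=O)(=O)c1c(C(C)C)cc(C(C)C)cc1C(C)C)c1ccc(O[Si](C(C)C)(C(C)C)C(C)C)c2C=CC(C)(C)Oc12 | intermediate
8 | {1-[2,2-dimethyl-5-(triisopropylsilyloxy)-2H-chromen-8-yl]ethenyl}lithium | [Li]C(=C)c1ccc(O[Si](C(C)C)(C(C)C)C(C)C)c2C=CC(C)(C)Oc12 | intermediate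
9 | 2-[2,2-dimethyl-5-(triisopropylsilyloxy)-2H-chromen-8-yl]prop-2-enoic acid | C=C(C(=O)O)c1ccc(O[Si](C(C)C)(C(C)C)C(C)C)c2C=CC(C)(C)Oc12 | intermediate
10 | benzene-1,3,5-triol (phloroglucinol) | Oc1cc(O)cc(O)c1 | starting material
11 | 3,5-bis(triisopropylsilyloxy)phenol | Oc1cc(O[Si](C(C)C)(C(C)C)C(C)C)cc(O[Si](C(C)C)(C(C)C)C(C)C)c1 | intermediate
12 | 2-[2,2-dimethyl-5-(triisopropylsilyloxy)-2H-chromen-8-yl]prop-2-enoyl chloride | C=C(C(=O)Cl)c1ccc(O[Si](C(C)C)(C(C)C)C(C)C)c2C=CC(C)(C)Oc12 | intermediate
13 | bromomagnesium 3,5-bis(triisopropylsilyloxy)phenolate | Br[Mg]Oc1cc(O[Si](C(C)C)(C(C)C)C(C)C)cc(O[Si](C(C)C)(C(C)C)C(C)C)c1 | intermediate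
14 | 2-[2,2-dimethyl-5-(triisopropylsilyloxy)-2H-chromen-8-yl]-1-[2-hydroxy-4,6-bis(triisopropylsilyloxy)phenyl]prop-2-en-1-one | C=C(C(=O)c1c(O)cc(O[Si](C(C)C)(C(C)C)C(C)C)cc1O[Si](C(C)C)(C(C)C)C(C)C)c1ccc(O[Si](C(C)C)(C(C)C)C(C)C)c2C=CC(C)(C)Oc12 | intermediate
15 | rac-3-[2,2-dimethyl-5-(triisopropylsilyloxy)-2H-chromen-8-yl]-5,7-bis(triisopropylsilyloxy)chroman-4-one | CC1(C)C=Cc2c(O[Si](C(C)C)(C(C)C)C(C)C)ccc(C3COc4cc(O[Si](C(C)C)(C(C)C)C(C)C)cc(O[Si](C(C)C)(C(C)C)C(C)C)c4C3=O)c2O1 | intermediate
16 | (3R,4R)-3-[2,2-dimethyl-5-(triisopropylsilyloxy)-2H-chromen-8-yl]-5,7-bis(triisopropylsilyloxy)chroman-4-ol | CC1(C)C=Cc2c(O[Si](C(C)C)(C(C)C)C(C)C)ccc([C@@H]3COc4cc(O[Si](C(C)C)(C(C)C)C(C)C)cc(O[Si](C(C)C)(C(C)C)C(C)C)c4[C@@H]3O)c2O1 | intermediate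
17 | (3R)-3-[2,2-dimethyl-5-(triisopropylsilyloxy)-2H-chromen-8-yl]-5,7-bis(triisopropylsilyloxy)chroman-4-one | CC1(C)C=Cc2c(O[Si](C(C)C)(C(C)C)C(C)C)ccc([C@@H]3COc4cc(O[Si](C(C)C)(C(C)C)C(C)C)cc(O[Si](C(C)C)(C(C)C)C(C)C)c4C3=O)c2O1 | intermediate
18 | (3R)-5,7-dihydroxy-3-(5-hydroxy-2,2-dimethyl-2H-chromen-8-yl)chroman-4-one | CC1(C)C=Cc2c(O)ccc([C@@H]3COc4cc(O)cc(O)c4C3=O)c2O1 | target

**Totals**
Total step count: 10. Longest linear sequence: 9 steps (steps 1–5 and 7–10); step 6 is a one-step side branch.

**Steps most likely to fail**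

1. Step 7. The phenolate may be acylated at oxygen, or the acryloyl chloride may be consumed by conjugate addition or polymerisation, instead of the templated C-acylation; ring closure may also stay incomplete. The fallback reverses the bond order with known chemistry, sets out from 9 and 11 and comes back at 15. Acid 9 is methylated (Me3SiCHN2, MeOH/toluene) to methyl 2-[2,2-dimethyl-5-(triisopropylsilyloxy)-2H-chromen-8-yl]prop-2-enoate F1. Phenol 11 is added to it by base-catalysed oxa-Michael addition (Cs2CO3 cat., MeCN) to give methyl rac-3-[3,5-bis(triisopropylsilyloxy)phenoxy]-2-[2,2-dimethyl-5-(triisopropylsilyloxy)-2H-chromen-8-yl]propanoate F2, which makes O1–C2 first. Me3SnOH (1,2-dichloroethane, 80 °C) gives rac-3-[3,5-bis(triisopropylsilyloxy)phenoxy]-2-[2,2-dimethyl-5-(triisopropylsilyloxy)-2H-chromen-8-yl]propanoic acid F3. Intramolecular Friedel–Crafts acylation of the highly activated ring ((CF3CO)2O, CH2Cl2, 0 °C, short contact) then closes C4–C4a and gives 15.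

2. Step 8. Hydride transfer to the C4 carbonyl may be slow because it is flanked by the 5-silyloxy group and the ortho-substituted 3-aryl group, or C3 epimerisation may not keep pace with reduction, so the dynamic resolution stays incomplete. The fallback sets out from 15 and comes back at 17, skipping 16 and step 9. Soft enolisation (Me3SiOTf, Et3N, CH2Cl2, 0 °C) gives 3-[2,2-dimethyl-5-(triisopropylsilyloxy)-2H-chromen-8-yl]-5,7-bis(triisopropylsilyloxy)-4-(trimethylsilyloxy)-2H-chromene F4. Enantioselective protonation of this silyl enol ether (toluene, −78 °C) with the Lewis acid-assisted chiral Brønsted acid from SnCl4 and (R)-BINOL monomethyl ether (both catalytic) and 2,6-dimethylphenol as stoichiometric proton source should give 17. This is a known reaction type for silyl enol ethers of 2-aryl cycloalkanones; the BINOL enantiomer is expected by analogy and has to be confirmed on the first run.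

3. Step 2. O-alkylation of the hydrogen-bonded, weakly nucleophilic 2-OH by the tertiary propargylic chloride may fail, through elimination of the chloride to the enyne or through silyl loss under DBU. The fallback builds the pyran by condensation instead of alkylation/rearrangement, sets out from 2 and comes back at 6, bypassing 4 and 5. Phenol 2, 3-methylbut-2-enal and PhB(OH)2 (propionic acid cat., toluene, reflux with water removal) give, by boron-templated ortho-hydroxyalkylation at the free ortho carbon, 1-[4-(2-methylprop-1-en-1-yl)-2-phenyl-5-(triisopropylsilyloxy)-4H-1,3,2-benzodioxaborinin-8-yl]ethan-1-one F5. On continued heating this expels the boron unit to an ortho-quinone methide that closes by oxa-6π electrocyclisation to 6.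

**Further compounds**
F1 | step 7 | methyl 2-[2,2-dimethyl-5-(triisopropylsilyloxy)-2H-chromen-8-yl]prop-2-enoate | C=C(C(=O)OC)c1ccc(O[Si](C(C)C)(C(C)C)C(C)C)c2C=CC(C)(C)Oc12
F2 | step 7 | methyl rac-3-[3,5-bis(triisopropylsilyloxy)phenoxy]-2-[2,2-dimethyl-5-(triisopropylsilyloxy)-2H-chromen-8-yl]propanoate | COC(=O)C(COc1cc(O[Si](C(C)C)(C(C)C)C(C)C)cc(O[Si](C(C)C)(C(C)C)C(C)C)c1)c1ccc(O[Si](C(C)C)(C(C)C)C(C)C)c2C=CC(C)(C)Oc12
F3 | step 7 | rac-3-[3,5-bis(triisopropylsilyloxy)phenoxy]-2-[2,2-dimethyl-5-(triisopropylsilyloxy)-2H-chromen-8-yl]propanoic acid | OC(=O)C(COc1cc(O[Si](C(C)C)(C(C)C)C(C)C)cc(O[Si](C(C)C)(C(C)C)C(C)C)c1)c1ccc(O[Si](C(C)C)(C(C)C)C(C)C)c2C=CC(C)(C)Oc12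
F4 | step 8 | 3-[2,2-dimethyl-5-(triisopropylsilyloxy)-2H-chromen-8-yl]-5,7-bis(triisopropylsilyloxy)-4-(trimethylsilyloxy)-2H-chromene | CC1(C)C=Cc2c(O[Si](C(C)C)(C(C)C)C(C)C)ccc(C3=C(O[Si](C)(C)C)c4c(O[Si](C(C)C)(C(C)C)C(C)C)cc(O[Si](C(C)C)(C(C)C)C(C)C)cc4OC3)c2O1
F5 | step 2 | 1-[4-(2-methylprop-1-en-1-yl)-2-phenyl-5-(triisopropylsilyloxy)-4H-1,3,2-benzodioxaborinin-8-yl]ethan-1-one | CC(=O)c1ccc(O[Si](C(C)C)(C(C)C)C(C)C)c2C(C=C(C)C)OB(c3ccccc3)Oc12
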